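**Retrosynthetic overview**
1. The target is a diaryl ether of two benzene rings that are both bought; no ring is formed in the route and there is no stereocentre.
2. Last disconnection: the two C–Br bonds on ring B (ortho and para to the free OH), made by electrophilic bromination of phenol 5.
3. The phenol OH of ring B comes from an aldehyde by Dakin oxidation of aldehyde 3.
4. The diaryl ether C–O bond comes from SNAr of 2,4-dibromo-6-methoxyphenol (ring A, bromines already in place) on 2-fluorobenzaldehyde (ring B).

Assumption: the target is achiral, so "single enantiomer" asks for nothing further; compounds 1 and 2 are taken as catalogue chemicals.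

**Route**

Step 1
Reactants: 1 2,4-dibromo-6-methoxyphenol; 2 2-fluorobenzaldehyde
Product: 3 2-(2,4-dibromo-6-methoxyphenoxy)benzaldehyde
Conditions: K2CO3 (1.5 equiv), DMAc, 130 °C, N2
Reagents that add atoms: none
Why: Nucleophilic aromatic substitution (SNAr, addition–elimination), in which the ortho-formyl group activates the C–F bond of 2 toward the phenoxide of 1 while the unactivated aryl bromides of 1 stay untouched; no stereocentre is created.

Step 2
Reactants: 3 2-(2,4-dibromo-6-methoxyphenoxy)benzaldehyde
Product: 5 2-(2,4-dibromo-6-methoxyphenoxy)phenol, via aryl formate 4 (not isolated)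
Conditions: mCPBA (1.3 equiv), CH2Cl2, 0 °C to rt; aq. Na2S2O3/NaHCO3 wash; then K2CO3 (0.2 equiv), MeOH, rt
Reagents that add atoms: mCPBA (3-chloroperoxybenzoic acid), O=C(OO)c1cccc(Cl)c1
Why: Dakin-type Baeyer–Villiger oxidation, in which the aryl group bearing the ortho-aryloxy donor migrates to oxygen in the peracid adduct to give formate 4, which base-catalysed methanolysis cleaves to the phenol; aryl bromides and the methyl ether are inert and no stereocentre is involved.

Step 3
Reactants: 5 2-(2,4-dibromo-6-methoxyphenoxy)phenol
Product: 7 2,4-dibromo-6-(2,4-dibromo-6-methoxyphenoxy)phenol, via para-monobromide 6 (not isolated)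
Conditions: Br2 (2.05 equiv, added dropwise), AcOH, rt
Reagents that add atoms: bromine, BrBr
Why: Electrophilic aromatic substitution (phenol bromination), in which the free OH of ring B directs bromine first para and then ortho to itself, while ring A is deactivated by two bromines and its only site para to OMe is flanked by both of them; no stereocentre is created.

**Compound list**
1 | 2,4-dibromo-6-methoxyphenol | COc1cc(Br)cc(Br)c1O | starting material
2 | 2-fluorobenzaldehyde | O=Cc1ccccc1F | starting material
3 | 2-(2,4-dibromo-6-methoxyphenoxy)benzaldehyde | COc1cc(Br)cc(Br)c1Oc1ccccc1C=O | intermediate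
4 | 2-(2,4-dibromo-6-methoxyphenoxy)phenyl formate | COc1cc(Br)cc(Br)c1Oc1ccccc1OC=O | intermediate
5 | 2-(2,4-dibromo-6-methoxyphenoxy)phenol | COc1cc(Br)cc(Br)c1Oc1ccccc1O | intermediate
6 | 4-bromo-2-(2,4-dibromo-6-methoxyphenoxy)phenol | COc1cc(Br)cc(Br)c1Oc1cc(Br)ccc1O | intermediate
7 | 2,4-dibromo-6-(2,4-dibromo-6-methoxyphenoxy)phenol | COc1cc(Br)cc(Br)c1Oc1cc(Br)cc(Br)c1O | target

**Totals**
Total step count: 3. Longest linear sequence: 3 steps (1 → 3 → 5 → 7).

**Steps most likely to fail, each with a fallback**

Step 1 (the phenoxide of 1 is ortho,ortho-disubstituted and weakly nucleophilic, so SNAr on the moderately activated aldehyde 2 may stall or the aldehyde may degrade at 130 °C). The fallback sets out from 1 and uses a far stronger SNAr acceptor whose activating group is later turned into the OH. Compound 1 is condensed with 1-fluoro-2-nitrobenzene (K2CO3, DMF, 80 °C) to give 1,5-dibromo-3-methoxy-2-(2-nitrophenoxy)benzene F1. The nitro group is reduced without touching the aryl bromides (Fe powder, NH4Cl, EtOH/H2O, 80 °C) to 2-(2,4-dibromo-6-methoxyphenoxy)aniline F2. Diazotisation (NaNO2, aq. H2SO4, 0 °C) gives 2-(2,4-dibromo-6-methoxyphenoxy)benzenediazonium hydrogensulfate F3, which is hydrolysed by warming in dilute aqueous H2SO4. Both ortho positions of ring A are blocked, so radical or cationic ring closure to a dibenzofuran is not available. The sequence comes back to the route at phenol 5.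

Step 2 (hydride instead of aryl migration would give the benzoic acid, and the electron-rich product can be over-oxidised). The fallback sets out from 1 and replaces the aldehyde by a methyl ketone, where aryl migration has no hydride competitor. Compound 1 and 1-(2-fluorophenyl)ethanone (K2CO3, DMAc, 130 °C) give 1-[2-(2,4-dibromo-6-methoxyphenoxy)phenyl]ethanone F4. Baeyer–Villiger oxidation (mCPBA, CF3CO2H, CH2Cl2, rt) gives 2-(2,4-dibromo-6-methoxyphenoxy)phenyl acetate F5. Methanolysis (K2CO3, MeOH, rt) comes back to the route at phenol 5.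

Step 3 (a third bromine may enter ring B para to the ether oxygen, or ring A may be attacked, giving mixtures that are hard to separate). The fallback sets out from 1 and brings ring B in with both bromines already fixed by the building block. Compound 1 and 2,4-dibromo-6-fluorobenzaldehyde (K2CO3, DMF, 90 °C; fluoride is displaced far faster than either bromide) give 2,4-dibromo-6-(2,4-dibromo-6-methoxyphenoxy)benzaldehyde F6. Dakin oxidation (mCPBA, CH2Cl2, rt) gives 2,4-dibromo-6-(2,4-dibromo-6-methoxyphenoxy)phenyl formate F7. Methanolysis (K2CO3 cat., MeOH, rt) comes back to the route at target 7.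

**Further compounds**
F1 | step 1 | 1,5-dibromo-3-methoxy-2-(2-nitrophenoxy)benzene | COc1cc(Br)cc(Br)c1Oc1ccccc1[N+](=O)[O-]
F2 | step 1 | 2-(2,4-dibromo-6-methoxyphenoxy)aniline | COc1cc(Br)cc(Br)c1Oc1ccccc1N
F3 | step 1 | 2-(2,4-dibromo-6-methoxyphenoxy)benzenediazonium hydrogensulfate | COc1cc(Br)cc(Br)c1Oc1ccccc1[N+]#N.OS(=O)(=O)[O-]
F4 | step 2 | 1-[2-(2,4-dibromo-6-methoxyphenoxy)phenyl]ethanone | COc1cc(Br)cc(Br)c1Oc1ccccc1C(C)=O
F5 | step 2 | 2-(2,4-dibromo-6-methoxyphenoxy)phenyl acetate | COc1cc(Br)cc(Br)c1Oc1ccccc1OC(C)=O
F6 | step 3 | 2,4-dibromo-6-(2,4-dibromo-6-methoxyphenoxy)benzaldehyde | COc1cc(Br)cc(Br)c1Oc1cc(Br)cc(Br)c1C=O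
F7 | step 3 | 2,4-dibromo-6-(2,4-dibromo-6-methoxyphenoxy)phenyl formate | COc1cc(Br)cc(Br)c1Oc1cc(Br)cc(Br)c1OC=O
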